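## Structural features

The target is an achiral, flat molecule built from two aromatic units. Ring A is a 1,2,3,5-tetrasubstituted benzene (A1 CH2 link, A2 OMe, A4 OH, A6 CH2OMe). The other unit is a 3-methylisocoumarin whose benzenoid ring B is substituted on five of its six carbons (C4a, C5, C6, C8, C8a; only C7 carries hydrogen, so the ring is pentasubstituted) and whose pyranone ring C is an enol lactone. The two units are joined by one methylene between A1 and C5, flanked on ring A by OMe and CH2OMe and on ring B by C4a and the C6 hydroxyl. There is no stereocentre and no stereogenic double bond, so nothing stereochemical has to be set or preserved. Three points are fragile: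

- the enol lactone, which nucleophiles open and whose C3–C4 double bond can be hydrogenated;
- the benzylic methyl ether at A6, which can be hydrogenolysed and whose oxygen can capture an electrophilic centre on the benzylic carbon at A1 to close a cyclic ether;
- the bis(electron-rich aryl)methane, which is sensitive to strong acid and to oxidants.

The real difficulty is ring B: five contiguous substituents, with the C6 oxygen free but the chelated peri oxygen at C8 methylated. That is the opposite of what selective demethylation next to a carbonyl delivers, and ring A poses the same free/methylated problem. The key step uses the fact that C7 (H), C8 (OMe), C8a (carboxyl) and C4a (carbon) coincide with C3, C4, C5 and C6 of a 4-methoxy-6-methyl-2-pyrone-5-carboxylate. C5 (with the ring A benzyl group) and C6 (with its oxygen) can then come from the two carbons of a silyl ynol ether, so ring B is made with every substituent in place and its two oxygens already differentiated.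

## Logic of the disconnections

**24 to 23.** The C6 O–H is traced back to an O–Si bond. A silyl ether is the form in which this oxygen leaves the key step, so no separate protection is spent. The forward step must remove silicon without opening the enol lactone, which calls for buffered fluoride.

**23 to 22.** The lactone bond C1–O2 is cut, giving a methyl ester and a methyl ketone on neighbouring ring B carbons. This removes ring C and exposes an ortho-toluate pattern. The forward step is an enol lactonisation that must leave the silyl ether and the diarylmethane intact.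

**22 to 21.** The A4 O–H is traced back to an O–benzyl bond. The benzyl group is cleaved before ring C exists, so no C3–C4 double bond is present during hydrogenation. The forward step must still spare the benzylic methyl ether at A6.

**21 to 18.** The C3–C4 bond is cut between the benzylic carbon on C4a and the acetyl carbon. This reduces the side chain to an aryl methyl group ortho to an ester. The forward step needs selective deprotonation of that methyl group in the presence of the diarylmethane CH2, and a single acylation.

**18 to 4 and 16.** The bonds C4a–C5 and C6–C7 are cut. Ring B falls apart into a pyrone that carries C7, C8, C8a and C4a with their substituents and an ynol ether that carries C5 and C6 together with all of ring A. This is the largest simplification of the route. It demands a regioselective cycloaddition between a diene of moderate reactivity and a heat- and acid-sensitive alkyne.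

**16 to 13.** The C–O bond of the ynol ether and the O–Si bond are cut, leading to a terminal alkyne. The forward step is oxygen transfer to the acetylide followed by O-silylation. This was preferred to ester homologation because an arylacetate carries acidic benzylic hydrogens that would compete for the carbenoid base.

**13 to 12 to 10.** The terminal alkyne carbon and then the aldehyde carbon of the arylacetaldehyde are removed, two one-carbon homologations back to a benzaldehyde. Both forward steps build the A1 benzylic CH2 from a carbonyl. No leaving group is ever placed on that carbon, which the A6 methoxymethyl oxygen could displace.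

**10 to 9 to 8.** The A2 O–CH3 bond is cut, and the A2 O–H is then traced back to a second benzyl ether. The symmetric bis(benzyl ether) is differentiated by the aldehyde, which activates only the ortho ether toward chelation-controlled cleavage. The forward steps need that chelation to be selective and then a simple methylation.

**8 to 6 to 5.** The A1–CHO bond and the benzylic O–CH3 bond are cut, leading to a symmetric commercial benzyl alcohol. The forward formylation must go ortho to the methoxymethyl group and not between the two benzyloxy groups.

**4 to 3 to 1.** The C4 O–CH3 bond is cut, then the lactone bond O1–C2 and the bond from C5 to the acetyl carbon, leading to a commercial keto diester. The forward steps need C-acylation, lactonisation onto the distal ester and O-methylation at the 4-oxygen.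

## Other disconnections considered

**Alternative 1:** ring A is cut at A1–A2 and A5–A6 and assembled on a preformed ring B benzoate. In the forward direction the ynone methyl 4-(benzyloxy)-2-methoxy-5-(4-methoxybut-2-ynoyl)benzoate (A1) would react with 1,1-dimethoxy-3-(trimethylsilyloxy)buta-1,3-diene (A2). The diene CH2 terminus would bond to the alkyne carbon bearing CH2OMe (A5–A6) and the ketene acetal carbon to the acyl-bearing alkyne carbon (A1–A2). Loss of one methoxy group and of silicon would then give the benzophenone A3.

- In its favour: the cycloaddition of 1,1-dialkoxy-3-siloxy dienes with acetylenic ketones is an established reaction type, so on precedent this alternative is the better plan. It also delivers ring A with A4–OH free and A2–OMe in one operation, without a protecting group, which is better than the three operations the chosen route spends on that differentiation.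
- Against it: A3 is a diaryl ketone between two very electron-rich rings, and it must be reduced to CH2. The ionic intermediates of that reduction sit next to the A6 methoxymethyl oxygen. Ring B of A3 also carries hydrogen at the future C4a, so the C3–C4 unit would have to be introduced late, at a position between an ester and the aroyl (later benzyl) group.
- Comparison: structurally it builds the easier ring and leaves the pentasubstituted ring B to be completed by other means, whereas the chosen plan makes ring B complete. Mechanistically both are [4+2] additions followed by an aromatising extrusion, with the alternative being the better-matched pair. In step economy the alternative is worse, because deoxygenation and the late C4a functionalisation add several operations after its key step.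

**Alternative 2:** ring B is cut at C8a–C4a and unfolded into a polyketide-like chain. The precursor is the dioxinone A4, which carries the 3-benzyl-2,4-dioxopentyl chain with a ketal-masked terminal ketone. An amine base and then acid would let the dioxinone alpha carbon add to the chain ketone, and dehydration would give the benzodioxinone A5.

- In its favour: the aromatisation of diketo-dioxinones to resorcylates is known, so on precedent it is the better plan, and it runs at room temperature, where it is also better than a 120 °C cycloaddition. Its regiochemistry is fixed by connectivity, which is equal to the chosen plan. The C6 hydroxyl emerges free while the C8 oxygen is tied up in the acetonide, so the two oxygens are differentiated, again equal.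
- Against it: A4 is a 2-substituted 1,3-diketone carrying a dioxinone and a ketal. Its assembly needs C-benzylation between two carbonyls with a ring A benzylic electrophile, which is the species most prone to capture by the A6 ether oxygen, and O-alkylation competes. After the key step the C8 oxygen appears as the chelated peri hydroxyl, which must be methylated while the C6 hydroxyl is protected.
- Comparison: both plans build ring B with all carbons in place. The mechanism of the alternative is milder and better precedented. Its route is longer, because the C8 methylation requires protection of the C6 hydroxyl and a fragile acyclic precursor has to be made and carried.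

**Alternative 3:** ring B is cut at C8a–C4a and C7–C6 at the dihydro oxidation level. Methyl acetoacetate (A6) and the crotonate A7 would condense under alkoxide base, by Michael addition and then Claisen condensation, to the cyclohexanedione ester A8 as a diastereomer mixture.

- In its favour: the chemistry is classical and cheap, its regiochemistry is unambiguous, and it needs neither high temperature nor a sensitive ynol ether. On reliability of reaction type it is the better plan.
- Against it: the Michael acceptor is alpha,beta-disubstituted and hindered. A8 must be dehydrogenated in the presence of the oxidisable, easily halogenated ring A. The two phenols that result must then be differentiated (silylation of the non-chelated one, methylation of the chelated one) before the intermediate of the chosen route is reached.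
- Comparison: structurally it delivers the same ring B carbon pattern but neither aromatic nor differentiated. Mechanistically it is safer. In step economy it is worse by about three operations on the ring B side. For that reason it serves below as the fallback for the key step and not as the main plan.

Key step: step 10

## Route

Remark: oxygen-centred salts formed by simple deprotonation in the flask (alkoxides, phenoxides) are regarded as the parent compound; carbon-centred lithium species and covalent intermediates are numbered.

Step 1
Reactants: 1 dimethyl 3-oxopentanedioate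
Product: 3 methyl 4-hydroxy-6-methyl-2-oxo-2H-pyran-5-carboxylate, via C-acetylated keto diester 2 (not isolated)
Conditions: MgCl2, pyridine, AcCl, CH2Cl2, 0 °C to rt; aq. HCl wash; crude 2, TsOH·H2O (cat.), toluene, reflux
Reagents that add atoms: acetyl chloride, CC(=O)Cl
Why: Soft-enolisation C-acylation of the magnesium chelate of the β-keto diester puts the acetyl group on an α-carbon; under acid the acetyl enol oxygen attacks the distal ester (lactonisation with loss of methanol) and the ring tautomerises to the 4-hydroxy-2-pyrone.

Step 2
Reactants: 3 methyl 4-hydroxy-6-methyl-2-oxo-2H-pyran-5-carboxylate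
Product: 4 methyl 4-methoxy-6-methyl-2-oxo-2H-pyran-5-carboxylate
Conditions: Me2SO4, K2CO3, acetone, reflux
Reagents that add atoms: dimethyl sulfate, COS(=O)(=O)OC
Why: O-Alkylation of the vinylogous acid with a hard methylating agent is the usual way to 4-methoxy-2-pyrones; the isomeric 2-methoxy-4-pyrone is the expected minor by-product and should be separable.

Step 3
Reactants: 5 [3,5-bis(benzyloxy)phenyl]methanol
Product: 6 1,3-bis(benzyloxy)-5-(methoxymethyl)benzene
Conditions: NaH, MeI, THF, 0 °C to rt
Reagents that add atoms: methyl iodide, CI
Why: Williamson etherification of a primary benzylic alcohol; the aryl benzyl ethers are inert.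

Step 4
Reactants: 6 1,3-bis(benzyloxy)-5-(methoxymethyl)benzene
Product: 8 2,4-bis(benzyloxy)-6-(methoxymethyl)benzaldehyde, via Vilsmeier iminium chloride 7 (not isolated)
Conditions: POCl3, DMF, 0 °C to 70 °C; then aq. NaOAc, rt
Reagents that add atoms: N,N-dimethylformamide, CN(C)C=O; water, O
Why: Vilsmeier–Haack formylation; in 3,5-dialkoxybenzyl systems the position ortho to the CH2 group and para to one alkoxy group is favoured over the more hindered position between the two alkoxy groups, and the benzylic methyl ether does not react with the chloroiminium reagent.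

Step 5
Reactants: 8 2,4-bis(benzyloxy)-6-(methoxymethyl)benzaldehyde
Product: 9 4-(benzyloxy)-2-hydroxy-6-(methoxymethyl)benzaldehyde
Conditions: MgBr2·OEt2 (3 equiv), toluene–Et2O, 80 °C; 1 M HCl work-up
Reagents that add atoms: none
Why: Chelation-controlled debenzylation: magnesium bridges the aldehyde oxygen and the ortho ether oxygen in a six-membered chelate and bromide removes only that benzyl group; the para benzyl ether cannot chelate, and the methoxymethyl oxygen would need a seven-membered chelate and offers only a methyl carbon.

Step 6
Reactants: 9 4-(benzyloxy)-2-hydroxy-6-(methoxymethyl)benzaldehyde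
Product: 10 4-(benzyloxy)-2-methoxy-6-(methoxymethyl)benzaldehyde
Conditions: MeI, K2CO3, DMF, rt
Reagents that add atoms: methyl iodide, CI
Why: Williamson methylation of the hydrogen-bonded phenol; this fixes the A2-OMe / A4-OBn differentiation.

Step 7
Reactants: 10 4-(benzyloxy)-2-methoxy-6-(methoxymethyl)benzaldehyde
Product: 12 [4-(benzyloxy)-2-methoxy-6-(methoxymethyl)phenyl]acetaldehyde, via methyl enol ether 11 (not isolated)
Conditions: MeOCH2PPh3Cl, KOt-Bu, THF, 0 °C to rt; then 1 M aq. H2SO4, THF, 40 °C
Reagents that add atoms: (methoxymethyl)triphenylphosphonium chloride, COC[P+](c1ccccc1)(c1ccccc1)c1ccccc1.[Cl-]; water, O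
Why: Wittig methoxymethylenation of the non-enolisable aldehyde and hydrolysis of the enol ether give the homologous aldehyde; the A1 benzylic CH2 is made by protonation of an enol ether, so no benzylic leaving group arises next to the A6 methoxymethyl oxygen, and an acid with a non-nucleophilic counter-ion is used for the same reason.

Step 8
Reactants: 12 [4-(benzyloxy)-2-methoxy-6-(methoxymethyl)phenyl]acetaldehyde
Product: 13 5-(benzyloxy)-1-methoxy-3-(methoxymethyl)-2-(prop-2-yn-1-yl)benzene
Conditions: MeC(O)C(N2)P(O)(OMe)2, K2CO3, MeOH, 0 °C to rt
Reagents that add atoms: dimethyl (1-diazo-2-oxopropyl)phosphonate, CC(=O)C(=[N+]=[N-])P(=O)(OC)OC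
Why: Seyferth–Gilbert homologation with the Ohira–Bestmann reagent converts the aldehyde into the terminal alkyne under carbonate base, mild enough to limit aldol reaction of 12 and propargyl-to-allene isomerisation of 13.

Step 9
Reactants: 13 5-(benzyloxy)-1-methoxy-3-(methoxymethyl)-2-(prop-2-yn-1-yl)benzene
Product: 16 {3-[4-(benzyloxy)-2-methoxy-6-(methoxymethyl)phenyl]prop-1-yn-1-yl}oxy-tri(propan-2-yl)silane, via lithium acetylide 14 (not isolated), via lithium ynolate 15 (not isolated)
Conditions: n-BuLi, THF, −78 °C; LiOOt-Bu (from t-BuOOH and LiN(SiMe3)2), −78 to 0 °C; i-Pr3SiOTf, −78 °C; hexane/aq. NaHCO3 work-up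
Reagents that add atoms: tert-butyl hydroperoxide, CC(C)(C)OO; triisopropylsilyl trifluoromethanesulfonate, CC(C)[Si](C(C)C)(C(C)C)OS(=O)(=O)C(F)(F)F
Why: Oxidation of a lithium acetylide by lithium tert-butyl peroxide (oxygen transfer with loss of tert-butoxide) gives the ynolate, and the bulky silyl triflate silylates it on oxygen to an isolable triisopropylsilyl ynol ether; the benzylic hydrogens of 13 are not touched because the acetylide is formed first with one equivalent of base.

Step 10
Reactants: 4 methyl 4-methoxy-6-methyl-2-oxo-2H-pyran-5-carboxylate; 16 {3-[4-(benzyloxy)-2-methoxy-6-(methoxymethyl)phenyl]prop-1-yn-1-yl}oxy-tri(propan-2-yl)silane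
Product: 18 methyl 3-[4-(benzyloxy)-2-methoxy-6-(methoxymethyl)benzyl]-6-methoxy-2-methyl-4-[(triisopropylsilyl)oxy]benzoate, via bicyclic lactone adduct 17 (not isolated)
Conditions: 4 (2 equiv), 2,6-di-tert-butyl-4-methylpyridine (0.1 equiv), toluene, 120 °C, sealed tube, argon
Reagents that add atoms: none
Why: Proposed new method: the electron-poor diene 4, whose C6 is activated by the 5-ester and, through the diene, by the lactone carbonyl, should be attacked at C6 by the nucleophilic benzyl-bearing β-carbon of 16, and the oxygen-bearing carbon should then close onto the enol-ether carbon C3, in a strongly asynchronous inverse-electron-demand [4+2] cycloaddition that gives the 2-oxabicyclo[2.2.2]octadienone 17. At the reaction temperature 17 should lose CO2 by retro-[4+2], which makes the sequence irreversible and leaves the pentasubstituted benzene 18. The closest known reaction type is the cycloaddition of 2-pyrone-5-carboxylates with ynamines and alkoxyalkynes followed by loss of CO2; triisopropylsilyl ynol ethers serve as two-carbon partners in other thermal benzannulations, which speaks for their survival at this temperature. The carbocycle is closed by an intermolecular two-bond annulation (C4a–C5 and C6–C7), not by cyclisation of a tethered chain. No stereocentre remains, because the two bridgehead centres of 17 form as a racemate and are destroyed on aromatisation. The step needs regioselectivity, secured by the polar match between the β-carbon of 16 and the doubly activated C6 of 4, and by the oxygenated carbon pairing with C3. It also needs the [4+2] path to win over [2+2] addition at the C5–C6 enoate, which the irreversible CO2 loss favours. The hindered pyridine keeps traces of acid from hydrolysing 16, and 4 is used in excess because it is the cheaper partner.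

Step 11
Reactants: 18 methyl 3-[4-(benzyloxy)-2-methoxy-6-(methoxymethyl)benzyl]-6-methoxy-2-methyl-4-[(triisopropylsilyl)oxy]benzoate
Product: 21 methyl 3-[4-(benzyloxy)-2-methoxy-6-(methoxymethyl)benzyl]-6-methoxy-2-(2-oxopropyl)-4-[(triisopropylsilyl)oxy]benzoate, via benzylic lithium species 19 (not isolated), via lithium hemiaminal alkoxide 20 (not isolated)
Conditions: LiN(i-Pr)2 (1.15 equiv), THF, −78 °C; MeC(O)N(OMe)Me, −78 to 0 °C; aq. NH4Cl
Reagents that add atoms: N-methoxy-N-methylacetamide, CC(=O)N(C)OC
Why: Lateral lithiation of the ortho-toluate methyl group (anion stabilised by the ester) and acylation with a Weinreb amide, whose tetrahedral chelate 20 prevents over-addition and proton transfer until work-up; the di-ortho-substituted ester resists self-condensation, and the diarylmethane CH2, being meta to the ester, is much less acidic.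

Step 12
Reactants: 21 methyl 3-[4-(benzyloxy)-2-methoxy-6-(methoxymethyl)benzyl]-6-methoxy-2-(2-oxopropyl)-4-[(triisopropylsilyl)oxy]benzoate
Product: 22 methyl 3-[4-hydroxy-2-methoxy-6-(methoxymethyl)benzyl]-6-methoxy-2-(2-oxopropyl)-4-[(triisopropylsilyl)oxy]benzoate
Conditions: H2 (1 atm), 10% Pd/C, EtOAc, rt, stopped at full conversion
Reagents that add atoms: none
Why: Hydrogenolysis of the aryl benzyl ether is placed before ring C is formed, so no enol-lactone double bond is exposed to hydrogen; aryl benzyl ethers should cleave faster than the hindered benzylic methyl ether of ring A in an aprotic solvent.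

Step 13
Reactants: 22 methyl 3-[4-hydroxy-2-methoxy-6-(methoxymethyl)benzyl]-6-methoxy-2-(2-oxopropyl)-4-[(triisopropylsilyl)oxy]benzoate
Product: 23 5-[4-hydroxy-2-methoxy-6-(methoxymethyl)benzyl]-8-methoxy-3-methyl-6-[(triisopropylsilyl)oxy]-1H-isochromen-1-one
Conditions: TsOH·H2O (0.2 equiv), toluene, 80 °C
Reagents that add atoms: none
Why: Acid-catalysed enol lactonisation: the enol oxygen of the methyl ketone attacks the neighbouring ester, and loss of methanol gives the conjugated isocoumarin; the aryl silyl ether tolerates catalytic sulfonic acid in toluene.

Step 14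
Reactants: 23 5-[4-hydroxy-2-methoxy-6-(methoxymethyl)benzyl]-8-methoxy-3-methyl-6-[(triisopropylsilyl)oxy]-1H-isochromen-1-one
Product: 24 6-hydroxy-5-[4-hydroxy-2-methoxy-6-(methoxymethyl)benzyl]-8-methoxy-3-methyl-1H-isochromen-1-one (CNP0481202.0)
Conditions: Bu4NF, AcOH, THF, 0 °C
Reagents that add atoms: none
Why: Fluoride cleavage of the aryl silyl ether; buffering with acetic acid keeps the phenoxide and fluoride from opening the enol lactone.

## Compound list

1 | dimethyl 3-oxopentanedioate (dimethyl 1,3-acetonedicarboxylate) | COC(=O)CC(=O)CC(=O)OC | starting material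
2 | dimethyl 2-acetyl-3-oxopentanedioate | COC(=O)CC(=O)C(C(C)=O)C(=O)OC | intermediate
3 | methyl 4-hydroxy-6-methyl-2-oxo-2H-pyran-5-carboxylate | COC(=O)c1c(C)oc(=O)cc1O | intermediate
4 | methyl 4-methoxy-6-methyl-2-oxo-2H-pyran-5-carboxylate | COC(=O)c1c(C)oc(=O)cc1OC | intermediate
5 | [3,5-bis(benzyloxy)phenyl]methanol | OCc1cc(OCc2ccccc2)cc(OCc2ccccc2)c1 | starting material
6 | 1,3-bis(benzyloxy)-5-(methoxymethyl)benzene | COCc1cc(OCc2ccccc2)cc(OCc2ccccc2)c1 | intermediate
7 | N-{[2,4-bis(benzyloxy)-6-(methoxymethyl)phenyl]methylidene}-N-methylmethanaminium chloride | COCc1cc(OCc2ccccc2)cc(OCc2ccccc2)c1C=[N+](C)C.[Cl-] | intermediate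
8 | 2,4-bis(benzyloxy)-6-(methoxymethyl)benzaldehyde | COCc1cc(OCc2ccccc2)cc(OCc2ccccc2)c1C=O | intermediate
9 | 4-(benzyloxy)-2-hydroxy-6-(methoxymethyl)benzaldehyde | COCc1cc(OCc2ccccc2)cc(O)c1C=O | intermediate
10 | 4-(benzyloxy)-2-methoxy-6-(methoxymethyl)benzaldehyde | COCc1cc(OCc2ccccc2)cc(OC)c1C=O | intermediate
11 | 5-(benzyloxy)-1-methoxy-2-(2-methoxyethenyl)-3-(methoxymethyl)benzene (E/Z mixture) | COC=Cc1c(COC)cc(OCc2ccccc2)cc1OC | intermediate
12 | [4-(benzyloxy)-2-methoxy-6-(methoxymethyl)phenyl]acetaldehyde | COCc1cc(OCc2ccccc2)cc(OC)c1CC=O | intermediate
13 | 5-(benzyloxy)-1-methoxy-3-(methoxymethyl)-2-(prop-2-yn-1-yl)benzene | COCc1cc(OCc2ccccc2)cc(OC)c1CC#C | intermediate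
14 | {3-[4-(benzyloxy)-2-methoxy-6-(methoxymethyl)phenyl]prop-1-yn-1-yl}lithium | [Li]C#CCc1c(COC)cc(OCc2ccccc2)cc1OC | intermediate
15 | lithium 3-[4-(benzyloxy)-2-methoxy-6-(methoxymethyl)phenyl]prop-1-yn-1-olate | [Li+].[O-]C#CCc1c(COC)cc(OCc2ccccc2)cc1OC | intermediate
16 | {3-[4-(benzyloxy)-2-methoxy-6-(methoxymethyl)phenyl]prop-1-yn-1-yl}oxy-tri(propan-2-yl)silane | COCc1cc(OCc2ccccc2)cc(OC)c1CC#CO[Si](C(C)C)(C(C)C)C(C)C | intermediate
17 | methyl 7-[4-(benzyloxy)-2-methoxy-6-(methoxymethyl)benzyl]-5-methoxy-1-methyl-3-oxo-8-[(triisopropylsilyl)oxy]-2-oxabicyclo[2.2.2]octa-5,7-diene-6-carboxylate (racemic) | CC12OC(=O)C(C(OC)=C1C(=O)OC)C(O[Si](C(C)C)(C(C)C)C(C)C)=C2Cc1c(COC)cc(OCc2ccccc2)cc1OC | intermediate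
18 | methyl 3-[4-(benzyloxy)-2-methoxy-6-(methoxymethyl)benzyl]-6-methoxy-2-methyl-4-[(triisopropylsilyl)oxy]benzoate | COC(=O)c1c(OC)cc(O[Si](C(C)C)(C(C)C)C(C)C)c(Cc2c(COC)cc(OCc3ccccc3)cc2OC)c1C | intermediate
19 | ({2-[4-(benzyloxy)-2-methoxy-6-(methoxymethyl)benzyl]-5-methoxy-6-(methoxycarbonyl)-3-[(triisopropylsilyl)oxy]phenyl}methyl)lithium | [Li]Cc1c(C(=O)OC)c(OC)cc(O[Si](C(C)C)(C(C)C)C(C)C)c1Cc1c(COC)cc(OCc2ccccc2)cc1OC | intermediate
20 | lithium 1-{2-[4-(benzyloxy)-2-methoxy-6-(methoxymethyl)benzyl]-5-methoxy-6-(methoxycarbonyl)-3-[(triisopropylsilyl)oxy]phenyl}-2-[methoxy(methyl)amino]propan-2-olate (racemic) | [Li+].[O-]C(C)(Cc1c(C(=O)OC)c(OC)cc(O[Si](C(C)C)(C(C)C)C(C)C)c1Cc1c(COC)cc(OCc2ccccc2)cc1OC)N(C)OC | intermediate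
21 | methyl 3-[4-(benzyloxy)-2-methoxy-6-(methoxymethyl)benzyl]-6-methoxy-2-(2-oxopropyl)-4-[(triisopropylsilyl)oxy]benzoate | COC(=O)c1c(OC)cc(O[Si](C(C)C)(C(C)C)C(C)C)c(Cc2c(COC)cc(OCc3ccccc3)cc2OC)c1CC(C)=O | intermediate
22 | methyl 3-[4-hydroxy-2-methoxy-6-(methoxymethyl)benzyl]-6-methoxy-2-(2-oxopropyl)-4-[(triisopropylsilyl)oxy]benzoate | COC(=O)c1c(OC)cc(O[Si](C(C)C)(C(C)C)C(C)C)c(Cc2c(COC)cc(O)cc2OC)c1CC(C)=O | intermediate
23 | 5-[4-hydroxy-2-methoxy-6-(methoxymethyl)benzyl]-8-methoxy-3-methyl-6-[(triisopropylsilyl)oxy]-1H-isochromen-1-one | COCc1cc(O)cc(OC)c1Cc1c(O[Si](C(C)C)(C(C)C)C(C)C)cc(OC)c2c(=O)oc(C)cc12 | intermediate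
24 | 6-hydroxy-5-[4-hydroxy-2-methoxy-6-(methoxymethyl)benzyl]-8-methoxy-3-methyl-1H-isochromen-1-one | COCc1cc(O)cc(OC)c1Cc1c(O)cc(OC)c2c(=O)oc(C)cc12 | target

## Step count and least certain steps

Total step count: 14 (steps 1–2 for the pyrone, steps 3–9 for the ynol ether, step 10, steps 11–14 after it). Longest linear sequence: 12 steps (steps 3 to 14, from 5).

**Step 10 (key step).** The 4-methoxy group donates into the diene and the C6 methyl group hinders the first bond. The cycloaddition may therefore be outrun by thermal 1,3-migration of silicon from oxygen to carbon in 16 (ynol ether to silylketene), by adventitious hydrolysis of 16, or by [2+2] addition at the C5–C6 enoate; reversed regiochemistry is the less likely failure. The fallback builds ring B by the classical dihydroresorcylate route and uses only known reaction types. It sets out from 10 and comes back at 18.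
- Knoevenagel condensation of 10 with trimethyl phosphonoacetate (TiCl4, N-methylmorpholine, THF) would give methyl 3-[4-(benzyloxy)-2-methoxy-6-(methoxymethyl)phenyl]-2-(dimethoxyphosphoryl)prop-2-enoate F1.
- Conjugate reduction with NaBH4 would give methyl 3-[4-(benzyloxy)-2-methoxy-6-(methoxymethyl)phenyl]-2-(dimethoxyphosphoryl)propanoate F2.
- Horner–Wadsworth–Emmons reaction of F2 with acetaldehyde (NaH, THF) would give the crotonate A7; here too no benzylic leaving group is placed next to ring A.
- Michael–Claisen annulation of A7 with A6 (NaOMe, MeOH, reflux) would give A8.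
- Dehydrogenation (DDQ, 1,4-dioxane, reflux) would give methyl 3-[4-(benzyloxy)-2-methoxy-6-(methoxymethyl)benzyl]-4,6-dihydroxy-2-methylbenzoate F3.
- Silylation of the non-chelated hydroxyl (i-Pr3SiCl, imidazole, DMF) would give methyl 3-[4-(benzyloxy)-2-methoxy-6-(methoxymethyl)benzyl]-6-hydroxy-2-methyl-4-[(triisopropylsilyl)oxy]benzoate F4.
- Mitsunobu methylation of the chelated hydroxyl (MeOH, PPh3, diisopropyl azodicarboxylate) would give 18.

**Step 9.** Oxygen transfer to the acetylide may be incomplete, the ynolate may be silylated on carbon, or the ynol ether may be hydrolysed during work-up and chromatography. The fallback reaches the same ynolate by rearrangement of a dibromoketone enolate instead of acetylide oxidation. It sets out from 12 and comes back at 15. Addition of LiCHBr2 (from CH2Br2 and LiN(i-Pr)2, THF, −78 °C) to 12 would give 1,1-dibromo-3-[4-(benzyloxy)-2-methoxy-6-(methoxymethyl)phenyl]propan-2-ol F5. Oxidation with Dess–Martin periodinane would give 1,1-dibromo-3-[4-(benzyloxy)-2-methoxy-6-(methoxymethyl)phenyl]propan-2-one F6. Enolisation with LiN(SiMe3)2 and bromine–lithium exchange with n-BuLi (−78 °C to rt) would trigger the 1,2-shift to 15, which is silylated as in step 9.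

**Step 8.** Under carbonate in methanol, 12 may undergo aldol self-condensation before it is homologated, and 13 may isomerise to the arylallene. The fallback replaces the diazophosphonate by dibromo-olefination and carbenoid rearrangement. It sets out from 12 and comes back at 14. CBr4 and PPh3 (CH2Cl2, 0 °C) would give 5-(benzyloxy)-2-(3,3-dibromoprop-2-en-1-yl)-1-methoxy-3-(methoxymethyl)benzene F7. n-BuLi (2.1 equiv, THF, −78 °C) would convert F7 directly into 14, which is carried through the oxidation and silylation of step 9 without isolation of 13.

**Step 12.** Hydrogenolysis may not stop at the aryl benzyl ether and may go on to cleave the benzylic C–OMe bond at A6. The fallback removes the benzyl group without hydrogen. It sets out from 21 and comes back at 22. BCl3 with pentamethylbenzene as cation scavenger (CH2Cl2, −78 °C) would cleave the aryl benzyl ether by a Lewis-acid pathway, at a temperature where the aryl silyl ether, the methyl ethers and the benzylic methyl ether should survive.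

## Further compounds

F1 | step 10 | methyl 3-[4-(benzyloxy)-2-methoxy-6-(methoxymethyl)phenyl]-2-(dimethoxyphosphoryl)prop-2-enoate (E/Z mixture) | COC(=O)C(=Cc1c(COC)cc(OCc2ccccc2)cc1OC)P(=O)(OC)OC
F2 | step 10 | methyl 3-[4-(benzyloxy)-2-methoxy-6-(methoxymethyl)phenyl]-2-(dimethoxyphosphoryl)propanoate (racemic) | COC(=O)C(Cc1c(COC)cc(OCc2ccccc2)cc1OC)P(=O)(OC)OC
F3 | step 10 | methyl 3-[4-(benzyloxy)-2-methoxy-6-(methoxymethyl)benzyl]-4,6-dihydroxy-2-methylbenzoate | COC(=O)c1c(O)cc(O)c(Cc2c(COC)cc(OCc3ccccc3)cc2OC)c1C
F4 | step 10 | methyl 3-[4-(benzyloxy)-2-methoxy-6-(methoxymethyl)benzyl]-6-hydroxy-2-methyl-4-[(triisopropylsilyl)oxy]benzoate | COC(=O)c1c(O)cc(O[Si](C(C)C)(C(C)C)C(C)C)c(Cc2c(COC)cc(OCc3ccccc3)cc2OC)c1C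
F5 | step 9 | 1,1-dibromo-3-[4-(benzyloxy)-2-methoxy-6-(methoxymethyl)phenyl]propan-2-ol (racemic) | COCc1cc(OCc2ccccc2)cc(OC)c1CC(O)C(Br)Br
F6 | step 9 | 1,1-dibromo-3-[4-(benzyloxy)-2-methoxy-6-(methoxymethyl)phenyl]propan-2-one | COCc1cc(OCc2ccccc2)cc(OC)c1CC(=O)C(Br)Br
F7 | step 8 | 5-(benzyloxy)-2-(3,3-dibromoprop-2-en-1-yl)-1-methoxy-3-(methoxymethyl)benzene | COCc1cc(OCc2ccccc2)cc(OC)c1CC=C(Br)Br
F0 | step 12 | none | none
A1 | alternative 1 | methyl 4-(benzyloxy)-2-methoxy-5-(4-methoxybut-2-ynoyl)benzoate | COCC#CC(=O)c1cc(C(=O)OC)c(OC)cc1OCc1ccccc1
A2 | alternative 1 | 1,1-dimethoxy-3-(trimethylsilyloxy)buta-1,3-diene | COC(OC)=CC(=C)O[Si](C)(C)C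
A3 | alternative 1 | methyl 4-(benzyloxy)-5-[4-hydroxy-2-methoxy-6-(methoxymethyl)benzoyl]-2-methoxybenzoate | COCc1cc(O)cc(OC)c1C(=O)c1cc(C(=O)OC)c(OC)cc1OCc1ccccc1
A4 | alternative 2 | 6-{3-[4-(benzyloxy)-2-methoxy-6-(methoxymethyl)benzyl]-5-(2-methyl-1,3-dioxolan-2-yl)-2,4-dioxopentyl}-2,2-dimethyl-4H-1,3-dioxin-4-one | CC1(C)OC(=O)C=C(O1)CC(=O)C(Cc2c(COC)cc(OCc3ccccc3)cc2OC)C(=O)CC2(C)OCCO2
A5 | alternative 2 | 6-[4-(benzyloxy)-2-methoxy-6-(methoxymethyl)benzyl]-7-hydroxy-2,2-dimethyl-5-[(2-methyl-1,3-dioxolan-2-yl)methyl]-4H-1,3-benzodioxin-4-one | CC1(C)OC(=O)c2c(O1)cc(O)c(Cc3c(COC)cc(OCc4ccccc4)cc3OC)c2CC1(C)OCCO1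
A6 | alternative 3 | methyl 3-oxobutanoate (methyl acetoacetate) | CC(=O)CC(=O)OC
A7 | alternative 3 | methyl (E)-2-[4-(benzyloxy)-2-methoxy-6-(methoxymethyl)benzyl]but-2-enoate | C/C=C(/C(=O)OC)Cc1c(COC)cc(OCc2ccccc2)cc1OC
A8 | alternative 3 | methyl 3-[4-(benzyloxy)-2-methoxy-6-(methoxymethyl)benzyl]-2-methyl-4,6-dioxocyclohexane-1-carboxylate (mixture of diastereomers) | COC(=O)C1C(C)C(Cc2c(COC)cc(OCc3ccccc3)cc2OC)C(=O)CC1=O
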